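Ring A is cut back to two partners: cyclobutenone, which supplies C4a, C5, C6 and C8a, and a prenyl-bearing triisopropylsiloxyalkyne, which supplies C7 and C8. One thermal Danheiser benzannulation makes C8–C8a and C6–C7, re-closes C4a–C8a and delivers ring A as a 2-prenylresorcinol monosilyl ether. The step exploits the contiguous C8a(O1), C8(prenyl), C7(OH) array of ring A: alkyne polarization forces prenyl between the two oxygens and leaves them differentiated. Ring C is then grown from the C8a hydroxyl through a chromone, and C2 is set last by rhodium-catalysed asymmetric addition of the ring B boronic acid.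

Key step: step 4

Remark on the alkyne: a prenyl group at C8 requires the 5-methylhex-4-en-1-ynyl silyl ether (prenyl directly on the alkyne carbon); a 6-methylhept-5-en-1-ynyl ether would carry one CH2 too many and give homoprenyl.

Remark on the end game: ring C is closed without acid and C2 is set by catalyst control, because an SN2 etherification at a para-alkoxybenzylic carbinol and an acid-mediated acylation beside a prenyl group would each endanger the stereocentre or the olefin.

Assumption: (S)-MeO-F12-BIPHEP, (S)-6,6'-dimethoxy-2,2'-bis[bis(3,4,5-trifluorophenyl)phosphino]biphenyl, is taken to give 2S by analogy with (S)-biaryl bisphosphine rhodium catalysts on cyclic enones; the sense is to be confirmed on the first run and the antipodal ligand used if it is reversed.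

Step 1
Reactants: 1 3-oxocyclobutane-1-carboxylic acid
Product: 3 3-bromocyclobutan-1-one, via acyl hypobromite 2 (not isolated)
Conditions: HgO, Br2, MgSO4, CH2Cl2, reflux
Reagents that add atoms: bromine, BrBr
Why: Cristol–Firth variant of the Hunsdiecker bromodecarboxylation; the mercury carboxylate is brominated to hypobromite 2, which should lose CO2 in a radical chain and leave the ketone untouched.

Step 2
Reactants: 3 3-bromocyclobutan-1-one
Product: 4 cyclobut-2-en-1-one
Conditions: n-Bu3N, neat, rt, reduced pressure; distilled into a −78 °C trap, used at once as a cold toluene solution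
Reagents that add atoms: none
Why: E1cB dehydrobromination β to the ketone; the volatile enone leaves the basic medium as it forms, which should limit polymerization.

Step 3
Reactants: 5 ethyl 4-methylpent-3-enoate
Product: 8 [(5-methylhex-4-en-1-yn-1-yl)oxy]tri(propan-2-yl)silane, via dibromo enolate 6 (not isolated), via lithium ynolate 7 (not isolated)
Conditions: CH2Br2, LiTMP (lithium 2,2,6,6-tetramethylpiperidide), THF, −78 °C; add 5; LiHMDS (LiN(SiMe3)2); n-BuLi, −78 °C → rt; TIPSCl, −78 °C → rt
Reagents that add atoms: dibromomethane, BrCBr; chlorotri(propan-2-yl)silane, CC(C)[Si](Cl)(C(C)C)C(C)C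
Why: Kowalski ester homologation stopped at the ynolate: acylation of LiCHBr2 gives enolate 6, bromine–lithium exchange triggers the 1,2-shift of the prenyl group to ynolate 7, and the bulky silyl chloride should silylate on oxygen.

Step 4
Reactants: 4 cyclobut-2-en-1-one; 8 [(5-methylhex-4-en-1-yn-1-yl)oxy]tri(propan-2-yl)silane
Product: 13 2-(3-methylbut-2-en-1-yl)-3-[(triisopropylsilyl)oxy]phenol, via vinylketene 9 (not isolated), via vinylcyclobutenone 10 (not isolated), via dienylketene 11 (not isolated), via cyclohexadienone 12 (not isolated)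
Conditions: toluene, 80 °C → 110 °C, sealed vessel; 4 (1.0 equiv) added slowly to 8 (1.2 equiv)
Reagents that add atoms: none
Why: Heating opens 4 by 4π electrocyclic ring opening to vinylketene 9, whose ketene C=C adds to alkyne 8 in a regiospecific (2+2) cycloaddition to give 10; 4π opening of 10 then gives dienylketene 11, which closes by 6π electrocyclization to dienone 12 and tautomerizes to phenol 13. The closest known reaction type is the Danheiser benzannulation of cyclobutenones with siloxyalkynes to resorcinol monosilyl ethers. Ring A is closed by thermal disrotatory 6π electrocyclization (C4a–C8a), after C8–C8a and C6–C7 have been made in the (2+2) step. No stereocenter is formed. The step needs regiocontrol only: oxygen polarization makes the prenyl-bearing alkyne carbon the nucleophile that bonds to the ketene carbonyl carbon, so prenyl must end between the new hydroxyl and the silyloxy group. Slow addition of 4 to excess hot 8 keeps the ketene concentration low and so should limit self-condensation and acylation of 13.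

Step 5
Reactants: 13 2-(3-methylbut-2-en-1-yl)-3-[(triisopropylsilyl)oxy]phenol
Product: 15 2-hydroxy-3-(3-methylbut-2-en-1-yl)-4-[(triisopropylsilyl)oxy]benzaldehyde, via salicyl alcohol 14 (not isolated)
Conditions: MgCl2, Et3N, (CH2O)n, THF, reflux
Reagents that add atoms: paraformaldehyde (formaldehyde unit), C=O
Why: Casnati–Skattebøl ortho-formylation: the magnesium phenoxide delivers formaldehyde to the only free ortho carbon (the future C4a), and alcohol 14 is oxidized in the flask by a second formaldehyde (Oppenauer-type hydride transfer); no acid meets the ortho-prenylphenol.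

Step 6
Reactants: 15 2-hydroxy-3-(3-methylbut-2-en-1-yl)-4-[(triisopropylsilyl)oxy]benzaldehyde
Product: 16 1-{2-hydroxy-3-(3-methylbut-2-en-1-yl)-4-[(triisopropylsilyl)oxy]phenyl}prop-2-yn-1-ol (racemic)
Conditions: HC≡CMgBr (3 equiv), THF, 0 °C → rt; aq. NH4Cl
Reagents that add atoms: ethynylmagnesium bromide, C#C[Mg]Br
Why: Grignard 1,2-addition of an acetylide to the aldehyde; one equivalent is spent on the phenol, and the new carbinol centre needs no control because it is oxidized in the next step.

Step 7
Reactants: 16 1-{2-hydroxy-3-(3-methylbut-2-en-1-yl)-4-[(triisopropylsilyl)oxy]phenyl}prop-2-yn-1-ol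
Product: 19 8-(3-methylbut-2-en-1-yl)-7-[(triisopropylsilyl)oxy]-4H-chromen-4-one, via ynone 17 (not isolated), via enaminone 18 (not isolated)
Conditions: MnO2, CH2Cl2, rt; filter; Et2NH, THF, rt → 40 °C
Reagents that add atoms: none
Why: MnO2 should oxidize the benzylic propargylic alcohol selectively to ynone 17; conjugate addition of Et2NH gives enaminone 18, and the phenol oxygen closes ring C by 6-endo addition–elimination with release of the amine, the amine-mediated chromone synthesis that avoids 5-exo closure (any residual 18 should close on silica gel).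

Step 8
Reactants: 20 4-bromophenol; 21 isoprene (2-methylbuta-1,3-diene)
Product: 23 6-bromo-2,2-dimethylchroman, via prenylphenol 22 (not isolated)
Conditions: AgOSO2CF3 (5 mol%), ClCH2CH2Cl, rt → 50 °C
Reagents that add atoms: none
Why: Silver triflate-catalysed Friedel–Crafts prenylation ortho to the hydroxyl, followed by Markovnikov hydroalkoxylation of the prenyl olefin in 22; bromine blocks the para position.

Step 9
Reactants: 23 6-bromo-2,2-dimethylchroman
Product: 26 (2,2-dimethylchroman-6-yl)boronic acid, via aryllithium 24 (not isolated), via lithium triisopropoxyborate 25 (not isolated)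
Conditions: n-BuLi, THF, −78 °C; B(OiPr)3, −78 °C → rt; 1 M HCl
Reagents that add atoms: triisopropyl borate, CC(C)OB(OC(C)C)OC(C)C; water, O
Why: Bromine–lithium exchange, borylation of the aryllithium and acidic hydrolysis of the borate; the chroman ether is inert.

Step 10
Reactants: 19 8-(3-methylbut-2-en-1-yl)-7-[(triisopropylsilyl)oxy]-4H-chromen-4-one; 26 (2,2-dimethylchroman-6-yl)boronic acid
Product: 27 (2S)-2-(2,2-dimethylchroman-6-yl)-8-(3-methylbut-2-en-1-yl)-7-[(triisopropylsilyl)oxy]chroman-4-one
Conditions: [RhCl(C2H4)2]2 (2.5 mol%), (S)-MeO-F12-BIPHEP (5.5 mol%), KOH (10 mol%), 26 (2.5 equiv), toluene/H2O, 20–30 °C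
Reagents that add atoms: none
Why: Hayashi–Miyaura asymmetric 1,4-addition of an arylboronic acid to a chromone: the aryl–rhodium species adds across C2=C3 from the face set by the (S)-bisphosphine, which fixes C2 as S, and hydrolysis of the rhodium enolate releases the flavanone; the borate-buffered medium at low temperature should spare the silyl ether, the prenyl group and the new stereocentre.

Step 11
Reactants: 27 (2S)-2-(2,2-dimethylchroman-6-yl)-8-(3-methylbut-2-en-1-yl)-7-[(triisopropylsilyl)oxy]chroman-4-one
Product: 28 Euchrenone a17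
Conditions: TBAF (Bu4NF), AcOH (1 equiv each), THF, 0 °C
Reagents that add atoms: none
Why: Fluoride cleavage of the aryl silyl ether; the acetic acid buffer keeps the medium non-basic, so the flavanone should not racemize by reversible ring opening to the chalcone.

Compound list
1 | 3-oxocyclobutane-1-carboxylic acid | O=C1CC(C(=O)O)C1 | starting material
2 | 3-oxocyclobutane-1-carbonyl hypobromite | O=C1CC(C(=O)OBr)C1 | intermediate
3 | 3-bromocyclobutan-1-one | O=C1CC(Br)C1 | intermediate
4 | cyclobut-2-en-1-one | O=C1C=CC1 | intermediate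
5 | ethyl 4-methylpent-3-enoate | CCOC(=O)CC=C(C)C | starting material
6 | lithium 1,1-dibromo-5-methylhexa-1,4-dien-2-olate | [Li+].[O-]C(CC=C(C)C)=C(Br)Br | intermediate
7 | lithium 5-methylhex-4-en-1-yn-1-olate | [Li+].[O-]C#CCC=C(C)C | intermediate
8 | [(5-methylhex-4-en-1-yn-1-yl)oxy]tri(propan-2-yl)silane | CC(C)=CCC#CO[Si](C(C)C)(C(C)C)C(C)C | intermediate
9 | buta-1,3-dien-1-one (vinylketene) | C=CC=C=O | intermediate
10 | 4-ethenyl-2-(3-methylbut-2-en-1-yl)-3-[(triisopropylsilyl)oxy]cyclobut-2-en-1-one (racemic) | O=C1C(CC=C(C)C)=C(O[Si](C(C)C)(C(C)C)C(C)C)C1C=C | intermediate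
11 | (3E)-2-(3-methylbut-2-en-1-yl)-3-[(triisopropylsilyl)oxy]hexa-1,3,5-trien-1-one | O=C=C(CC=C(C)C)\C(O[Si](C(C)C)(C(C)C)C(C)C)=C/C=C | intermediate
12 | 2-(3-methylbut-2-en-1-yl)-3-[(triisopropylsilyl)oxy]cyclohexa-2,4-dien-1-one | O=C1CC=CC(O[Si](C(C)C)(C(C)C)C(C)C)=C1CC=C(C)C | intermediate
13 | 2-(3-methylbut-2-en-1-yl)-3-[(triisopropylsilyl)oxy]phenol | CC(C)=CCc1c(O)cccc1O[Si](C(C)C)(C(C)C)C(C)C | intermediate
14 | 2-(hydroxymethyl)-6-(3-methylbut-2-en-1-yl)-5-[(triisopropylsilyl)oxy]phenol | CC(C)=CCc1c(O)c(CO)ccc1O[Si](C(C)C)(C(C)C)C(C)C | intermediate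
15 | 2-hydroxy-3-(3-methylbut-2-en-1-yl)-4-[(triisopropylsilyl)oxy]benzaldehyde | CC(C)=CCc1c(O)c(C=O)ccc1O[Si](C(C)C)(C(C)C)C(C)C | intermediate
16 | 1-{2-hydroxy-3-(3-methylbut-2-en-1-yl)-4-[(triisopropylsilyl)oxy]phenyl}prop-2-yn-1-ol (racemic) | CC(C)=CCc1c(O)c(C(O)C#C)ccc1O[Si](C(C)C)(C(C)C)C(C)C | intermediate
17 | 1-{2-hydroxy-3-(3-methylbut-2-en-1-yl)-4-[(triisopropylsilyl)oxy]phenyl}prop-2-yn-1-one | CC(C)=CCc1c(O)c(C(=O)C#C)ccc1O[Si](C(C)C)(C(C)C)C(C)C | intermediate
18 | (2E)-3-(diethylamino)-1-{2-hydroxy-3-(3-methylbut-2-en-1-yl)-4-[(triisopropylsilyl)oxy]phenyl}prop-2-en-1-one | CCN(CC)/C=C/C(=O)c1ccc(O[Si](C(C)C)(C(C)C)C(C)C)c(CC=C(C)C)c1O | intermediate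
19 | 8-(3-methylbut-2-en-1-yl)-7-[(triisopropylsilyl)oxy]-4H-chromen-4-one | CC(C)=CCc1c(O[Si](C(C)C)(C(C)C)C(C)C)ccc2c1OC=CC2=O | intermediate
20 | 4-bromophenol | Oc1ccc(Br)cc1 | starting material
21 | isoprene (2-methylbuta-1,3-diene) | C=CC(C)=C | starting material
22 | 4-bromo-2-(3-methylbut-2-en-1-yl)phenol | CC(C)=CCc1cc(Br)ccc1O | intermediate
23 | 6-bromo-2,2-dimethylchroman (6-bromo-2,2-dimethyl-3,4-dihydro-2H-chromene) | CC1(C)CCc2cc(Br)ccc2O1 | intermediate
24 | (2,2-dimethylchroman-6-yl)lithium | [Li]c1ccc2OC(C)(C)CCc2c1 | intermediate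
25 | lithium (2,2-dimethylchroman-6-yl)tri(propan-2-yloxy)borate | [Li+].CC(C)O[B-](OC(C)C)(OC(C)C)c1ccc2OC(C)(C)CCc2c1 | intermediate
26 | (2,2-dimethylchroman-6-yl)boronic acid | CC1(C)CCc2cc(B(O)O)ccc2O1 | intermediate
27 | (2S)-2-(2,2-dimethylchroman-6-yl)-8-(3-methylbut-2-en-1-yl)-7-[(triisopropylsilyl)oxy]chroman-4-one | CC(C)=CCc1c(O[Si](C(C)C)(C(C)C)C(C)C)ccc2c1O[C@H](c1ccc3c(c1)CCC(C)(C)O3)CC2=O | intermediate
28 | Euchrenone a17, (2S)-2-(2,2-dimethylchroman-6-yl)-7-hydroxy-8-(3-methylbut-2-en-1-yl)chroman-4-one | CC(C)=CCc1c(O)ccc2c1O[C@H](c1ccc3c(c1)CCC(C)(C)O3)CC2=O | target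

Total step count: 11.
Longest linear sequence: 8 steps (steps 1, 2, 4, 5, 6, 7, 10 and 11, from 1 to 28).

Steps most likely to fail

Step 4. The process at risk is self-consumption of cyclobutenone and vinylketene 9 (polymerization, dimerization, acylation of the product phenol) running faster than capture of 9 by alkyne 8. The fallback gives up ring construction and places prenyl on an existing resorcinol ring by directed ortho-metalation. It sets out from no numbered compound but from commercial 1,3-bis(methoxymethoxy)benzene F1 and comes back to the route at 13. n-BuLi in THF at 0 °C should lithiate F1 between the two acetal oxygens to give [2,6-bis(methoxymethoxy)phenyl]lithium F2 in the flask. Prenyl bromide with catalytic CuI should then convert F2 into 1,3-bis(methoxymethoxy)-2-(3-methylbut-2-en-1-yl)benzene F3 by allylation at the lithiated carbon. Brief treatment of F3 with dilute HCl in MeOH at rt should free 2-(3-methylbut-2-en-1-yl)benzene-1,3-diol F4 before the prenyl olefin can cyclize onto a hydroxyl. One equivalent of TIPSCl with imidazole in CH2Cl2 should silylate one of the two equivalent hydroxyls of F4 to give 13.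

Step 10. The process at risk is weak or reversed facial discrimination at C2, together with carborhodation of the electron-rich chromone running slower than protodeboronation of 26. The fallback replaces catalyst control by resolution; it sets out from 19 (together with 26) and comes back at 27. The addition is run with [Rh(OH)(cod)]2 alone in dioxane/H2O, a highly active ligand set for this reaction. It should give racemic 2-(2,2-dimethylchroman-6-yl)-8-(3-methylbut-2-en-1-yl)-7-[(triisopropylsilyl)oxy]chroman-4-one F5 as the adduct. Preparative HPLC of F5 on a cellulose tris(3,5-dimethylphenylcarbamate) phase should then separate 27 from its enantiomer (2R)-2-(2,2-dimethylchroman-6-yl)-8-(3-methylbut-2-en-1-yl)-7-[(triisopropylsilyl)oxy]chroman-4-one F6 so that F6 is set aside.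

Step 3. The process at risk is α-deprotonation of the β,γ-unsaturated ester by LiCHBr2 or the amide bases in competition with addition to the carbonyl, which would return the ester or its conjugated isomer. The fallback makes the ynolate by oxidation of an acetylide instead of by rearrangement; it sets out from 5 and comes back at 7, which is silylated to 8 as in step 3. DIBAL-H (i-Bu2AlH) in CH2Cl2 at −78 °C should reduce 5 to 4-methylpent-3-enal F7 without over-reduction. Corey–Fuchs olefination of F7 with CBr4 and PPh3 should give 1,1-dibromo-5-methylhexa-1,4-diene F8 as a stable intermediate. Two equivalents of n-BuLi in THF at −78 °C should convert F8 into (5-methylhex-4-en-1-yn-1-yl)lithium F9 by exchange, rearrangement and deprotonation. Lithium tert-butyl peroxide F10 is made beforehand from anhydrous tert-butyl hydroperoxide and LiHMDS, and F10 should then transfer oxygen to the acetylide carbon of F9 to give 7.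

Further compounds
F1 | step 4 | 1,3-bis(methoxymethoxy)benzene | COCOc1cccc(OCOC)c1
F2 | step 4 | [2,6-bis(methoxymethoxy)phenyl]lithium | [Li]c1c(OCOC)cccc1OCOC
F3 | step 4 | 1,3-bis(methoxymethoxy)-2-(3-methylbut-2-en-1-yl)benzene | COCOc1cccc(OCOC)c1CC=C(C)C
F4 | step 4 | 2-(3-methylbut-2-en-1-yl)benzene-1,3-diol | CC(C)=CCc1c(O)cccc1O
F5 | step 10 | racemic 2-(2,2-dimethylchroman-6-yl)-8-(3-methylbut-2-en-1-yl)-7-[(triisopropylsilyl)oxy]chroman-4-one | CC(C)=CCc1c(O[Si](C(C)C)(C(C)C)C(C)C)ccc2c1OC(c1ccc3c(c1)CCC(C)(C)O3)CC2=O
F6 | step 10 | (2R)-2-(2,2-dimethylchroman-6-yl)-8-(3-methylbut-2-en-1-yl)-7-[(triisopropylsilyl)oxy]chroman-4-one | CC(C)=CCc1c(O[Si](C(C)C)(C(C)C)C(C)C)ccc2c1O[C@@H](c1ccc3c(c1)CCC(C)(C)O3)CC2=O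
F7 | step 3 | 4-methylpent-3-enal | CC(C)=CCC=O
F8 | step 3 | 1,1-dibromo-5-methylhexa-1,4-diene | CC(C)=CCC=C(Br)Br
F9 | step 3 | (5-methylhex-4-en-1-yn-1-yl)lithium | [Li]C#CCC=C(C)C
F10 | step 3 | lithium tert-butyl peroxide | [Li+].CC(C)(C)O[O-]
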